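The benzene ring is built, not bought. Its pattern (acyl at C1, hydroxyls at C2 and C5, para to each other, bromine at C4) is that of a 2-silyloxyfuran that has taken up a terminal ynone: ring bonds C1–C2 and C5–C6 are cut, so that C2–C5, both oxygens and the bromine come from 4-bromo-2-(tert-butyldimethylsilyloxy)furan and C1/C6 with the whole chiral side chain from an ethynyl ketone. One thermal [4+2] cycloaddition followed by opening of the oxygen bridge delivers the arene with all four substituents in place. The ynone carries the (R)-carbinol of (R)-linalool as its triethylsilyl ether.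

Key step: step 8

Remark on the chemistry: commercial (R)-(−)-linalool is assumed to be of high enantiomeric purity; no bond to its carbinol carbon is made or broken, so the target should be obtained as the (R) enantiomer.
Remark on the chemistry: tetronic acid is converted to the 4-bromobutenolide by exchange of the enolic hydroxyl for bromide (oxalyl bromide/DMF); electrophilic bromination would enter C3 and give the wrong diene.
Remark on the chemistry: the tertiary alcohol is silylated before the ynone is made, because a free β-hydroxy ynone would close by 6-endo oxa-Michael addition or cleave by retro-aldol reaction; triethylsilyl survives the Grignard step and leaves together with the aryl silyl ether under fluoride, and the diene carries tert-butyldimethylsilyl so that it can be isolated.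

Step 1
Reactants: 1 (R)-(−)-linalool
Product: 3 (R)-3,7-dimethyloct-6-ene-1,3-diol, via B-alkyl-9-borabicyclononane 2 (not isolated)
Conditions: 9-BBN (0.5 M in THF, 2.2 equiv), 0 °C → rt; then 3 M aq. NaOH, 30% H2O2, 0 °C → rt
Reagents that add atoms: hydrogen peroxide, OO
Why: Anti-Markovnikov hydroboration–oxidation, in which the bulky dialkylborane adds only to the monosubstituted alkene (boron to the terminal carbon) and leaves the trisubstituted alkene alone, the C–B bond is oxidised by alkaline peroxide, and the carbinol centre is not involved and keeps its configuration (the excess borane allows for any B–O bond formed at the hydroxyl, which the work-up hydrolyses).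

Step 2
Reactants: 3 (R)-3,7-dimethyloct-6-ene-1,3-diol
Product: 5 (R)-3-hydroxy-3,7-dimethyloct-6-enoic acid, via hydroxy aldehyde 4 (not isolated)
Conditions: 2,2,6,6-tetramethylpiperidin-1-oxyl (TEMPO, 0.2 equiv), PhI(OAc)2 (2.2 equiv), MeCN/H2O (1:1), 0 °C → rt
Reagents that add atoms: water, O
Why: Oxoammonium (TEMPO) oxidation with PhI(OAc)2 as terminal oxidant takes the primary alcohol through aldehyde 4 and its hydrate to the acid, cannot oxidise the tertiary alcohol, and uses no electrophilic halogen that would attack the trisubstituted alkene.

Step 3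
Reactants: 5 (R)-3-hydroxy-3,7-dimethyloct-6-enoic acid
Product: 7 (R)-3-hydroxy-N-methoxy-N,3,7-trimethyloct-6-enamide, via benzotriazolyl ester 6 (not isolated)
Conditions: MeNH(OMe)·HCl, EDC·HCl, 1-hydroxybenzotriazole (HOBt), N-methylmorpholine, CH2Cl2, 0 °C → rt
Reagents that add atoms: N,O-dimethylhydroxylamine hydrochloride, CNOC.Cl
Why: Carbodiimide-mediated amide coupling through the benzotriazolyl active ester gives the Weinreb amide, the hindered tertiary hydroxyl being too poor a nucleophile to compete with the amine.

Step 4
Reactants: 7 (R)-3-hydroxy-N-methoxy-N,3,7-trimethyloct-6-enamide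
Product: 8 (R)-N-methoxy-N,3,7-trimethyl-3-(triethylsilyloxy)oct-6-enamide
Conditions: TESOTf, 2,6-lutidine, CH2Cl2, −78 → 0 °C
Reagents that add atoms: triethylsilyl trifluoromethanesulfonate, CC[Si](CC)(CC)OS(=O)(=O)C(F)(F)F
Why: Silylation of a tertiary alcohol by a silyl triflate and a hindered pyridine base is reliable, the amide and alkene are inert to it, and the ether blocks the oxa-Michael and retro-aldol pathways that a free β-hydroxy ynone would have.

Step 5
Reactants: 8 (R)-N-methoxy-N,3,7-trimethyl-3-(triethylsilyloxy)oct-6-enamide; 9 ethynylmagnesium bromide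
Product: 11 (R)-5,9-dimethyl-5-(triethylsilyloxy)dec-8-en-1-yn-3-one, via bromomagnesium hemiaminal 10 (not isolated)
Conditions: HC≡CMgBr (0.5 M in THF, 2.5 equiv), THF, 0 °C; inverse quench into cold aq. NaHSO4/Et2O
Reagents that add atoms: ethynylmagnesium bromide (compound 9), C#C[Mg]Br
Why: Weinreb ketone synthesis, in which the alkynyl Grignard reagent adds once to give the chelated hemiaminal 10 that collapses to the ynone only on quench, while the acidic inverse quench protonates the released N,O-dimethylhydroxylamine before it can add to the ynone and the brief cold contact should leave the hindered silyl ether intact.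

Step 6
Reactants: 12 tetronic acid
Product: 13 4-bromofuran-2(5H)-one
Conditions: (COBr)2, N,N-dimethylformamide (DMF), CH2Cl2, 0 °C → rt
Reagents that add atoms: oxalyl bromide, O=C(Br)C(=O)Br
Why: Vilsmeier-type deoxyhalogenation of a vinylogous acid, in which the bromoiminium salt from DMF and oxalyl bromide activates the enolic oxygen and bromide replaces it by addition–elimination at C4 to give the known β-bromobutenolide.

Step 7
Reactants: 13 4-bromofuran-2(5H)-one
Product: 14 4-bromo-2-(tert-butyldimethylsilyloxy)furan
Conditions: TBSOTf, i-Pr2NEt, CH2Cl2, 0 °C; rapid filtration through basic Al2O3, used at once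
Reagents that add atoms: tert-butyldimethylsilyl trifluoromethanesulfonate, CC(C)(C)[Si](C)(C)OS(=O)(=O)C(F)(F)F
Why: Silyl dienol ether formation by soft enolisation, in which O-silylation of the lactone carbonyl and loss of a C5 proton to the hindered amine give the aromatic 2-silyloxyfuran, the vinylic bromide being safe because this base cannot add to C4.

Step 8
Reactants: 11 (R)-5,9-dimethyl-5-(triethylsilyloxy)dec-8-en-1-yn-3-one; 14 4-bromo-2-(tert-butyldimethylsilyloxy)furan
Product: 16 (R)-1-[4-bromo-2-(tert-butyldimethylsilyloxy)-5-hydroxyphenyl]-3,7-dimethyl-3-(triethylsilyloxy)oct-6-en-1-one, via oxygen-bridged cycloadduct 15 (not isolated)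
Conditions: 14 (1.5 equiv), PhMe (1 M), 60 °C, sealed tube, no Lewis acid
Reagents that add atoms: none
Why: Normal-electron-demand Diels–Alder reaction: the furan diene, its HOMO raised by the 2-silyloxy group, adds across the ynone triple bond (furan C2 to the acyl-bearing carbon, furan C5 to the terminal carbon) to give cycloadduct 15, whose bridge C–O bond at the silyloxy-bearing bridgehead ionises with help from the silyloxy lone pair, and loss of the proton at the other bridgehead aromatises. The closest known reaction type is the cycloaddition of 2-silyloxy- and 2-alkoxyfurans with acetylenic esters and ketones, which opens spontaneously to 4-oxygenated phenols. The six-membered carbocycle is closed by intermolecular [4+2] cycloaddition, and the oxygen bridge is then broken, so that the furan oxygen ends as the C5 phenol beside bromine and the silyl ether sits at C2 beside the ketone. No lasting stereocentre is made, since the two bridgehead centres of 15 disappear on aromatisation, and the (R) carbinol centre is a remote spectator. The step needs regioselectivity, which the substrate secures because the largest HOMO coefficient of the diene lies at furan C5 (remote terminus of the oxygenated diene, reinforced by bromine at C4) and the largest LUMO coefficient of the dienophile at the terminal alkyne carbon; a stepwise conjugate addition followed by ring closure would give the same connectivity. It also needs ring closure to win over open-chain vinylogous Mukaiyama–Michael products, which the absence of Lewis acid and fluoride favours, while the silyl ether keeps the tertiary oxygen from adding to the ynone and the isolated trisubstituted alkene is no dienophile.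

Step 9
Reactants: 16 (R)-1-[4-bromo-2-(tert-butyldimethylsilyloxy)-5-hydroxyphenyl]-3,7-dimethyl-3-(triethylsilyloxy)oct-6-en-1-one
Product: 17 (R)-1-(4-bromo-2,5-dihydroxyphenyl)-3-hydroxy-3,7-dimethyloct-6-en-1-one
Conditions: HF·pyridine, pyridine, THF, 0 °C → rt, polypropylene vessel, under argon
Reagents that add atoms: none
Why: Fluoride-driven desilylation (Si–F bond formation) cleaves the aryl silyl ether and the tertiary triethylsilyl ether in one operation, and the pyridine buffer should keep the medium mild enough that the tertiary β-hydroxy ketone neither dehydrates nor undergoes retro-aldol cleavage, the alkene and aryl bromide being inert.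

Compound list
1 | (R)-(−)-linalool, (3R)-3,7-dimethylocta-1,6-dien-3-ol | CC(C)=CCC[C@@](C)(O)C=C | starting material
2 | (3S)-1-(9-borabicyclo[3.3.1]nonan-9-yl)-3,7-dimethyloct-6-en-3-ol (same spatial arrangement as 1; the descriptor changes only because boron lowers the CIP rank of the C1–C2 arm) | CC(C)=CCC[C@@](C)(O)CCB1C2CCCC1CCC2 | intermediate
3 | (R)-3,7-dimethyloct-6-ene-1,3-diol | CC(C)=CCC[C@@](C)(O)CCO | intermediate
4 | (R)-3-hydroxy-3,7-dimethyloct-6-enal | CC(C)=CCC[C@@](C)(O)CC=O | intermediate
5 | (R)-3-hydroxy-3,7-dimethyloct-6-enoic acid | CC(C)=CCC[C@@](C)(O)CC(=O)O | intermediate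
6 | 1H-benzotriazol-1-yl (R)-3-hydroxy-3,7-dimethyloct-6-enoate | CC(C)=CCC[C@@](C)(O)CC(=O)On1nnc2ccccc12 | intermediate
7 | (R)-3-hydroxy-N-methoxy-N,3,7-trimethyloct-6-enamide | CC(C)=CCC[C@@](C)(O)CC(=O)N(C)OC | intermediate
8 | (R)-N-methoxy-N,3,7-trimethyl-3-(triethylsilyloxy)oct-6-enamide | CC(C)=CCC[C@@](C)(O[Si](CC)(CC)CC)CC(=O)N(C)OC | intermediate
9 | ethynylmagnesium bromide | C#C[Mg]Br | starting material
10 | bromomagnesium (5R)-3-[methoxy(methyl)amino]-5,9-dimethyl-5-(triethylsilyloxy)dec-8-en-1-yn-3-olate (both C3 epimers) | CC(C)=CCC[C@@](C)(O[Si](CC)(CC)CC)CC(O[Mg]Br)(C#C)N(C)OC | intermediate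
11 | (R)-5,9-dimethyl-5-(triethylsilyloxy)dec-8-en-1-yn-3-one | CC(C)=CCC[C@@](C)(O[Si](CC)(CC)CC)CC(=O)C#C | intermediate
12 | tetronic acid, furan-2,4(3H,5H)-dione | O=C1CC(=O)CO1 | starting material
13 | 4-bromofuran-2(5H)-one | O=C1C=C(Br)CO1 | intermediate
14 | 4-bromo-2-(tert-butyldimethylsilyloxy)furan | CC(C)(C)[Si](C)(C)Oc1cc(Br)co1 | intermediate
15 | (3R)-1-[5-bromo-1-(tert-butyldimethylsilyloxy)-7-oxabicyclo[2.2.1]hepta-2,5-dien-2-yl]-3,7-dimethyl-3-(triethylsilyloxy)oct-6-en-1-one (both bridgehead diastereomers) | CC(C)=CCC[C@@](C)(O[Si](CC)(CC)CC)CC(=O)C1=CC2OC1(O[Si](C)(C)C(C)(C)C)C=C2Br | intermediate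
16 | (R)-1-[4-bromo-2-(tert-butyldimethylsilyloxy)-5-hydroxyphenyl]-3,7-dimethyl-3-(triethylsilyloxy)oct-6-en-1-one | CC(C)=CCC[C@@](C)(O[Si](CC)(CC)CC)CC(=O)c1cc(O)c(Br)cc1O[Si](C)(C)C(C)(C)C | intermediate
17 | (R)-1-(4-bromo-2,5-dihydroxyphenyl)-3-hydroxy-3,7-dimethyloct-6-en-1-one | CC(C)=CCC[C@@](C)(O)CC(=O)c1cc(O)c(Br)cc1O | target

Total step count: 9. Longest linear sequence: 7 steps (steps 1–5, 8 and 9); the diene branch is 2 steps (6 and 7).

Steps most likely to fail

Step 8. The furan may add to the ynone only through C5 in an open-chain conjugate sense, the zwitterion being quenched before the second C–C bond forms. The bromine-deactivated diene may also be lost by protodesilylation through the phenol that the reaction itself produces, faster than it cycloadds. Silyl exchange between the two ring oxygens would be harmless, since step 9 removes both groups. The fallback abandons ring construction and acylates a preformed arene; it sets out from amide 8. Commercial 2,5-dibromobenzene-1,4-diol F1 is silylated (TBSCl, imidazole, DMF) to 1,4-dibromo-2,5-bis(tert-butyldimethylsilyloxy)benzene F2. A single bromine–magnesium exchange with i-PrMgCl·LiCl in THF should give [4-bromo-2,5-bis(tert-butyldimethylsilyloxy)phenyl]magnesium chloride F3, which is not isolated; the magnesium aryl is chosen because, unlike a lithium aryl, it should not suffer oxygen-to-carbon silyl migration. F3 adds to Weinreb amide 8 to form the chloromagnesium hemiaminal F4, and aqueous NH4Cl quench releases (R)-1-[4-bromo-2,5-bis(tert-butyldimethylsilyloxy)phenyl]-3,7-dimethyl-3-(triethylsilyloxy)oct-6-en-1-one F5. The surviving bromine is para to the acyl group by the symmetry of F2. Treatment of F5 under the conditions of step 9 removes all three silyl groups, and the fallback comes back to the route at target 17.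

Step 5. The N,O-dimethylhydroxylamine set free on quench may add in conjugate fashion to the terminal ynone, and the acid needed to prevent this may strip the triethylsilyl ether. The fallback makes the ynone by addition and oxidation, so that no amine is present when the ynone appears; it sets out from amide 8. Reduction with i-Bu2AlH (THF, −78 °C) stops at the diisobutylaluminium hemiaminal F6, which on work-up with aqueous potassium sodium tartrate gives (R)-3,7-dimethyl-3-(triethylsilyloxy)oct-6-enal F7. Addition of ethynylmagnesium bromide 9 (THF, −78 → 0 °C) should give (5R)-5,9-dimethyl-5-(triethylsilyloxy)dec-8-en-1-yn-3-ol F8 as a mixture of carbinol epimers. This is of no consequence, because oxidation with Dess–Martin periodinane (NaHCO3, CH2Cl2, 0 °C) removes that centre, and the fallback comes back to the route at ynone 11.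

Step 9. The hindered tertiary silyl ether may cleave slowly, and during the long exposure the β-oxygen may be lost by elimination, after which the freed ortho-phenol can close onto the enone to a chromanone. The fallback separates the two unmaskings so that the phenol is still blocked during the only operation in which an enone could form; it sets out from 16. Camphorsulfonic acid (catalytic) in MeOH at 0 °C should solvolyse only the triethylsilyl ether, aryl silyl ethers being slow to cleave under mild acid, and give (R)-1-[4-bromo-2-(tert-butyldimethylsilyloxy)-5-hydroxyphenyl]-3-hydroxy-3,7-dimethyloct-6-en-1-one F9. KHF2 in MeOH at rt, a mild reagent selective for phenolic silyl ethers, then frees the second phenol, and the fallback comes back to the route at target 17.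

Further compounds
F1 | step 8 | 2,5-dibromobenzene-1,4-diol (purchased) | Oc1cc(Br)c(O)cc1Br
F2 | step 8 | 1,4-dibromo-2,5-bis(tert-butyldimethylsilyloxy)benzene | CC(C)(C)[Si](C)(C)Oc1cc(Br)c(O[Si](C)(C)C(C)(C)C)cc1Br
F3 | step 8 | [4-bromo-2,5-bis(tert-butyldimethylsilyloxy)phenyl]magnesium chloride (LiCl complex, not isolated) | CC(C)(C)[Si](C)(C)Oc1cc(Br)c(O[Si](C)(C)C(C)(C)C)cc1[Mg]Cl
F4 | step 8 | chloromagnesium (3R)-1-[4-bromo-2,5-bis(tert-butyldimethylsilyloxy)phenyl]-1-[methoxy(methyl)amino]-3,7-dimethyl-3-(triethylsilyloxy)oct-6-en-1-olate (not isolated) | CC(C)=CCC[C@@](C)(O[Si](CC)(CC)CC)CC(O[Mg]Cl)(N(C)OC)c1cc(O[Si](C)(C)C(C)(C)C)c(Br)cc1O[Si](C)(C)C(C)(C)C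
F5 | step 8 | (R)-1-[4-bromo-2,5-bis(tert-butyldimethylsilyloxy)phenyl]-3,7-dimethyl-3-(triethylsilyloxy)oct-6-en-1-one | CC(C)=CCC[C@@](C)(O[Si](CC)(CC)CC)CC(=O)c1cc(O[Si](C)(C)C(C)(C)C)c(Br)cc1O[Si](C)(C)C(C)(C)C
F6 | step 5 | diisobutylaluminium (3R)-1-[methoxy(methyl)amino]-3,7-dimethyl-3-(triethylsilyloxy)oct-6-en-1-olate (not isolated) | CC(C)=CCC[C@@](C)(O[Si](CC)(CC)CC)CC(O[Al](CC(C)C)CC(C)C)N(C)OC
F7 | step 5 | (R)-3,7-dimethyl-3-(triethylsilyloxy)oct-6-enal | CC(C)=CCC[C@@](C)(O[Si](CC)(CC)CC)CC=O
F8 | step 5 | (5R)-5,9-dimethyl-5-(triethylsilyloxy)dec-8-en-1-yn-3-ol (both C3 epimers) | CC(C)=CCC[C@@](C)(O[Si](CC)(CC)CC)CC(O)C#C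
F9 | step 9 | (R)-1-[4-bromo-2-(tert-butyldimethylsilyloxy)-5-hydroxyphenyl]-3-hydroxy-3,7-dimethyloct-6-en-1-one | CC(C)=CCC[C@@](C)(O)CC(=O)c1cc(O)c(Br)cc1O[Si](C)(C)C(C)(C)C
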